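| flask | D | Q | E | remark | time |
|---|---|---|---|---|---|
| south-east | 20 mM | 19 mM | 40 µM | run made earlier |  |
| north-west | 20 mM | 19 mM | 20 µM | run made earlier |  |
| west | 20 mM | 19 mM | 80 µM | run made earlier |  |
| noon | 20 mM (fed, over 15 h) | 19.0 mM | 40 µM | all else is in the flask from the start; the feed brings no volume worth counting | 40 h |
| spring | 20 mM | 19.0 mM (fed, over 15 h) | 40 µM | all else is in the flask from the start; the feed brings no volume worth counting | 40 h |
| dusk | 20 mM | 19.0 mM | 40 µM | everything together at the start | 40 h |
| dawn | 20 mM (in portions, 5, over 15 h) | 19.0 mM | 40 µM | first portion at the start, last at 15 h | 40 h |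

| run | time / h | G / % | D / % |
|---|---|---|---|
| south-east | 10.0 | 39.5 | 0 |
| south-east | 20.0 | 54.4 | 0.2 |
| south-east | 30.0 | 62.8 | 0.5 |
| south-east | 40.0 | 68.5 | 0 |
| north-west | 4.00 | 10.2 | 0.3 |
| north-west | 8.00 | 18.7 | 0.4 |
| north-west | 20.0 | 35.0 | 0 |
| north-west | 50.0 | 53.9 | 0 |
| west | 6.00 | 45.5 | 0.2 |
| west | 15.0 | 66.9 | 0 |
| west | 30.0 | 77.2 | 0.2 |
| west | 50.0 | 82.8 | 0 |

(each reading ± 0.3 percentage points)



* the flask with the highest amount of G, in percent of the D charged ("all alike" if they lie within 1.5 percentage points) (noon / spring / dusk / dawn / all alike)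
* final G, as a percentage of the D charged, in noon
* final G, as a percentage of the D charged, in spring
* final G, as a percentage of the D charged, in dusk
* final G, as a percentage of the D charged, in dawn

In a one-step world [E] would just set the clock: D and Q, charged nearly equal, would follow 1/G = 1/a + S/t, with one ceiling a at every [E]. By symmetry that ceiling is the mean of the two charges, 97.5% of the D charged, and this is the zero of my scale. The first and last readings of a run give a. For the south-east run a is 90.7%, so its deficit, the symmetric ceiling less the ceiling read, is 6.8 percentage points.

| [E] | ceiling read | deficit |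
|---|---|---|
| 20 µM | 85.9% | 12 points |
| 40 µM | 90.7% | 6.8 points |
| 80 µM | 93.2% | 4.3 points |

Reading down, the deficit shrinks as [E] rises , so some D leaves by a path without E. I take that path to be D with Q, both paths first order in D, which makes the deficit follow [Q]/[E] while D is present.

For noon and dawn I keep the middle row as a rough figure, although Q is being consumed while D enters, so their deficit may lie somewhat below it. For spring, the north-west reading of D at 4.00 h, 0.3% with a scatter of 0.3 points, cannot be told from zero and says only that D is below 1% of its charge there. Taking the lifetime of D to go as 1/[E], I bound it at 40 µM by 0.434 h, far shorter than the feed of 15 h, so in my reckoning spring's ceiling returns to the symmetric one.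

Each feed costs a mean delay of 7.50 h. With S = 14.3 h from the south-east run, scaled by (a/z)² for spring, I reckon 64.8% for noon and dawn and 71.1% for spring. Dusk repeats the south-east reading of 68.5%, so I put spring highest.

The forecast, holding that “Dusk is expected highest”, gave dusk, with noon 63.5%, spring 63%, dusk 68.5% and dawn 63.5%, and it parts from my reckoning on spring.

The flasks give spring as the highest: noon 65.0%, spring 71.1%, dusk 68.1%, dawn 65.0%.

    D + Q → X (k = 22.0 M⁻¹ h⁻¹)
    D + E → E + J (k = 1.20 × 10⁵ M⁻¹ h⁻¹)
    Q + E + J → E + G (k = 1.10 × 10⁵ M⁻² h⁻¹)

In dusk, at the charged concentrations, D has a half-life of 0.14 h by the step with E against 1.7 h by the step with Q, a selectivity factor of 11.5 that leaves 8.01% of D for X, and dusk ends with X at 7.65%. Against the deficit of 6.8 points, noon holds X at 6.72% and dawn at 6.60%, while spring holds 0.116%. The neighbouring spring flask with 5.0 mM of D also holds X at 0.119%, with G at 89.4%.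

The earlier runs and the new flask are calculated on assumed constants; scatter was added.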